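**Retrosynthetic overview**
1. Bought-in pieces: 2,4-dimethoxybenzaldehyde 1 and HC≡CMgBr 2 (joined as propargylic alcohol 3, the aroyl–C3 unit) and 2-bromo-4,5-dimethoxybenzyl alcohol 4 (benzo ring, C1 and O2).
2. C4–C4a disconnection: Sonogashira coupling of 3 with 4 gives diol 5, which holds all 20 carbons.
3. Key disconnection, O2–C3 (enol-ether C–O bond): hydroxy-ynone 6, made from 5 by selective oxidation, is closed by a phosphine-catalysed 6-endo anti-Michael O–H addition to target 7.
4. Ring order: both benzene rings come from the starting materials; the pyran ring is the only ring formed, and it is formed last.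

Assumption: the target has no stereocentre (its only non-aromatic C=C is inside the ring), so no enantiocontrol is needed and the carbinol intermediates are carried as racemates.

**Step 1**
Reactants: 1 2,4-dimethoxybenzaldehyde; 2 ethynylmagnesium bromide (HC≡CMgBr, 0.5 M in THF)
Product: 3 1-(2,4-dimethoxyphenyl)prop-2-yn-1-ol (racemic)
Conditions: HC≡CMgBr (1.3 equiv), THF, 0 °C to rt; sat. aq. NH4Cl
Reagents that add atoms: ethynylmagnesium bromide 2, C#C[Mg]Br
Why: Grignard 1,2-addition of an alkynyl nucleophile to an aryl aldehyde; the new carbinol centre forms as a racemate, which does not matter because it becomes the ketone carbon in step 3.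

**Step 2**
Reactants: 3 1-(2,4-dimethoxyphenyl)prop-2-yn-1-ol; 4 (2-bromo-4,5-dimethoxyphenyl)methanol
Product: 5 1-(2,4-dimethoxyphenyl)-3-[2-(hydroxymethyl)-4,5-dimethoxyphenyl]prop-2-yn-1-ol (racemic)
Conditions: Pd(PhCN)2Cl2 (3 mol%), [HP(t-Bu)3]BF4 (6 mol%), CuI (2 mol%), i-Pr2NH (2.5 equiv), 1,4-dioxane, rt, argon
Reagents that add atoms: none
Why: Sonogashira coupling; the bulky, electron-rich P(t-Bu)3 ligand lets zerovalent palladium insert into the electron-rich aryl bromide at room temperature, which spares the acid- and heat-sensitive propargylic alcohol and tolerates both free OH groups (carbinol centre still racemic).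

**Step 3**
Reactants: 5 1-(2,4-dimethoxyphenyl)-3-[2-(hydroxymethyl)-4,5-dimethoxyphenyl]prop-2-yn-1-ol
Product: 7 (2,4-dimethoxyphenyl)(6,7-dimethoxy-1H-isochromen-3-yl)methanone (target), via hydroxy-ynone 6 (not isolated)
Conditions: (a) activated MnO2 (8 equiv), CH2Cl2, 0 °C to rt, stop when 5 is consumed; filter (Celite), evaporate; (b) PPh3 (20 mol%), AcOH (50 mol%), NaOAc (50 mol%), PhMe, 80 °C, argon
Reagents that add atoms: none
Why: Proposed new method: MnO2 first oxidises the doubly activated (benzylic and propargylic) secondary carbinol of 5 faster than the primary benzylic CH2OH, giving ynone 6 and erasing the racemic centre; PPh3 then adds to the ynone β-carbon (the alkyne carbon on the benzo ring), the zwitterion is protonated at Cα by the buffer or the neighbouring OH, and the resulting β-phosphonio enone is attacked at Cα by the tethered benzylic oxygen (6-endo-trig on a vinylphosphonium, with the β-carbon that a base- or π-acid-driven 5-exo oxa-Michael closure would use blocked by phosphorus), after which a 1,2-proton shift and β-elimination of PPh3 leave the O2–C3 bond and the ring C3=C4 alkene with no stereocentre; the closest known reaction types are the phosphine-catalysed α-umpolung (anti-Michael) addition of N–H and O–H pronucleophiles to 3-aryl-2-alkynoates under PPh3/AcOH/NaOAc and the phosphine-catalysed anti-Michael cyclisation of 2-hydroxyaryl ynones to aurones, which to our knowledge have not been used for a 6-endo closure by an aliphatic benzylic alcohol tethered through the β-aryl group to give a 3-aroyl-1H-isochromene.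

**Compound list**
1 | 2,4-dimethoxybenzaldehyde | COc1ccc(C=O)c(OC)c1 | starting material
2 | ethynylmagnesium bromide (HC≡CMgBr) | C#C[Mg]Br | starting material
3 | 1-(2,4-dimethoxyphenyl)prop-2-yn-1-ol (racemic) | COc1ccc(C(O)C#C)c(OC)c1 | intermediate
4 | (2-bromo-4,5-dimethoxyphenyl)methanol | COc1cc(Br)c(CO)cc1OC | starting material
5 | 1-(2,4-dimethoxyphenyl)-3-[2-(hydroxymethyl)-4,5-dimethoxyphenyl]prop-2-yn-1-ol (racemic) | COc1ccc(C(O)C#Cc2cc(OC)c(OC)cc2CO)c(OC)c1 | intermediate
6 | 1-(2,4-dimethoxyphenyl)-3-[2-(hydroxymethyl)-4,5-dimethoxyphenyl]prop-2-yn-1-one (achiral) | COc1ccc(C(=O)C#Cc2cc(OC)c(OC)cc2CO)c(OC)c1 | intermediate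
7 | (2,4-dimethoxyphenyl)(6,7-dimethoxy-1H-isochromen-3-yl)methanone (achiral) | COc1ccc(C(=O)C2=Cc3cc(OC)c(OC)cc3CO2)c(OC)c1 | target

**Step count and risks**
Total steps: 3 (step 3 is a telescoped oxidation/cyclisation with one purification). Longest linear sequence: 3 (1 → 3 → 5 → 7).

Most likely to fail, riskiest first: step 3, step 2, step 1.

Step 3 is the new step and carries two risks. The first is over-oxidation of the CH2OH of 5. The second and larger one is leakage into the 5-exo oxa-Michael product if free alkoxide forms instead of the phosphonium pathway. The fallback uses known chemistry, sets out from 3 and comes back at 7, and avoids both the selective oxidation and the phosphine step. Sonogashira coupling of 3 with commercial 2-bromo-4,5-dimethoxybenzaldehyde (PdCl2(PPh3)2, CuI, Et3N, THF, 50 °C) gives 2-[3-(2,4-dimethoxyphenyl)-3-hydroxyprop-1-yn-1-yl]-4,5-dimethoxybenzaldehyde F1. With AgOSO2CF3 (5 mol%) and Hantzsch ester (1.2 equiv) in CH2Cl2 at rt, the aldehyde oxygen closes 6-endo onto the silver-activated alkyne because this gives an aromatic 2-benzopyrylium ion. Hydride transfer to C1 then gives (2,4-dimethoxyphenyl)(6,7-dimethoxy-1H-isochromen-3-yl)methanol F2 (racemic). MnO2 in CH2Cl2 oxidises this allylic, benzylic carbinol, now the only alcohol present, to 7.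

Step 2 is next: the electron-rich bromide 4 is a slow coupling partner, and 3 can homocouple or ionise. The fallback sets out from 4 and comes back at 5, and it replaces the aryl–alkyne union with 3 by an acetylide addition to aldehyde 1. Compound 4 is coupled with the robust trimethylsilylacetylene (PdCl2(PPh3)2, CuI, Et3N, 70 °C) to give {4,5-dimethoxy-2-[(trimethylsilyl)ethynyl]phenyl}methanol F3. K2CO3 in MeOH removes the silyl group to give (2-ethynyl-4,5-dimethoxyphenyl)methanol F4. Double deprotonation (n-BuLi, 2.1 equiv, THF, −78 °C) and addition of aldehyde 1 then give 5 directly, so 3 is not needed.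

Step 1 is the least risky. Its weak points are bis-addition through BrMgC≡CMgBr and loss of the acid-labile terminal alkynol 3 on silica. The fallback sets out from 1 and comes back at 5. Lithium (trimethylsilyl)acetylide (Me3SiC≡CH, n-BuLi, THF, −78 °C) is added to 1 to give the silyl-capped, more robust 1-(2,4-dimethoxyphenyl)-3-(trimethylsilyl)prop-2-yn-1-ol F5 (racemic). F5 and 4 are then coupled in a fluoride-promoted one-pot desilylation/Sonogashira reaction (PdCl2(PPh3)2, CuI, CsF, DMF, 60 °C) to give 5 without ever isolating 3.

**Further compounds**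
F1 | step 3 | 2-[3-(2,4-dimethoxyphenyl)-3-hydroxyprop-1-yn-1-yl]-4,5-dimethoxybenzaldehyde (racemic) | COc1ccc(C(O)C#Cc2cc(OC)c(OC)cc2C=O)c(OC)c1
F2 | step 3 | (2,4-dimethoxyphenyl)(6,7-dimethoxy-1H-isochromen-3-yl)methanol (racemic) | COc1ccc(C(O)C2=Cc3cc(OC)c(OC)cc3CO2)c(OC)c1
F3 | step 2 | {4,5-dimethoxy-2-[(trimethylsilyl)ethynyl]phenyl}methanol | COc1cc(CO)c(C#C[Si](C)(C)C)cc1OC
F4 | step 2 | (2-ethynyl-4,5-dimethoxyphenyl)methanol | COc1cc(CO)c(C#C)cc1OC
F5 | step 1 | 1-(2,4-dimethoxyphenyl)-3-(trimethylsilyl)prop-2-yn-1-ol (racemic) | COc1ccc(C(O)C#C[Si](C)(C)C)c(OC)c1
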